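**Retrosynthetic overview**
- The quaternary C3–CH2 bond is cut last: conjugate addition of ferulenol (3‑farnesyl‑4‑hydroxycoumarin) to the vinyl ketone of (S)‑falcarinolone, as in the plant. It is run without protecting groups, and a chiral bifunctional catalyst sets the (S) quaternary carbon.
- Ferulenol: the pyranone ring is closed polyketide‑style, by Claisen condensation of an acetate‑derived enolate on a salicyloyl donor followed by lactonisation. The farnesyl group is already on the acetate unit, so one flask gives ferulenol.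
- (S)‑Falcarinolone: acryloyl transfer to the O,C‑dianion of a C14 diynol, whose carbinol comes from an enantioselective diyne addition to (Z)‑dec‑2‑enal.
- Ring order: the benzene ring is bought as the salicylate; the pyranone ring is formed in step 1; no other ring is needed.

Assumption: 2,2‑dimethyl‑4H‑1,3‑benzodioxin‑4‑one (salicylic acid acetonide) and (2E,6E)‑farnesyl bromide are taken as catalog compounds; all steps run under argon.

**Route**

Step 1
Reactants: 1 ethyl acetate; 2 (2E,6E)‑farnesyl bromide; 3 2,2‑dimethyl‑4H‑1,3‑benzodioxin‑4‑one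
Product: 6 ferulenol [4‑hydroxy‑3‑((2E,6E)‑3,7,11‑trimethyldodeca‑2,6,10‑trien‑1‑yl)‑2H‑chromen‑2‑one], via ethyl farnesylacetate 4 (not isolated), via open-chain keto ester 5 (not isolated)
Conditions: 1, LiN(iPr)2, THF, −78 °C; then 2, DMPU, −78 → −40 °C; then LiN(SiMe3)2 (2.2 equiv), −78 °C; then 3, −78 → 65 °C; 1 M HCl
Reagents that add atoms: none
Why: A polyketide‑type sequence in one flask, in which SN2 alkylation of lithio ethyl acetate by the allylic bromide (E,E geometry kept) gives 4, the enolate of 4 undergoes a crossed Claisen condensation on the acylal carbonyl of 3 (acetone is expelled and frees the ortho‑phenoxide of 5), and the phenoxide lactonises onto the ethyl ester (Dieckmann‑like, driven by the stable 4‑oxidocoumarin anion), so the farnesyl group is on carbon before the ring closes, no O‑alkyl isomer can form and no stereocentre is made.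

Step 2
Reactants: 7 dec‑2‑yn‑1‑ol
Product: 8 (Z)‑dec‑2‑en‑1‑ol
Conditions: H2 (1 atm), Pd/CaCO3 poisoned with Pb(OAc)2 (5 wt % Pd), quinoline, hexane, rt
Reagents that add atoms: none
Why: Lindlar‑type syn semi‑hydrogenation of the alkyne on lead‑poisoned palladium stops at the (Z)‑alkene, with quinoline suppressing over‑reduction.

Step 3
Reactants: 8 (Z)‑dec‑2‑en‑1‑ol
Product: 9 (Z)‑dec‑2‑enal
Conditions: TEMPO (10 mol %), PhI(OAc)2 (1.1 equiv), CH2Cl2, 0 °C → rt; used at once
Reagents that add atoms: none
Why: Oxoammonium (TEMPO) oxidation of the allylic alcohol under near‑neutral conditions gives the enal without Z to E isomerisation.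

Step 4
Reactants: 10 1,4‑bis(trimethylsilyl)buta‑1,3‑diyne
Product: 11 buta‑1,3‑diyn‑1‑yl(trimethyl)silane
Conditions: MeLi·LiBr (1.0 equiv), Et2O, 0 °C → rt; then 1 M HCl, 0 °C; kept as a titrated toluene solution
Reagents that add atoms: none
Why: Mono‑desilylation by nucleophilic attack of methyl on silicon cleaves one C–Si bond, the lithium diynide formed resists a second attack, and protonation gives the terminal diyne.

Step 5
Reactants: 9 (Z)‑dec‑2‑enal; 11 buta‑1,3‑diyn‑1‑yl(trimethyl)silane
Product: 13 (5S,6Z)‑tetradec‑6‑ene‑1,3‑diyn‑5‑ol, via silylated diynol 12 (not isolated)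
Conditions: 11 (3 equiv), Me2Zn (3 equiv), (S,S)‑ProPhenol [2,6‑bis{[(S)‑2‑(hydroxydiphenylmethyl)pyrrolidin‑1‑yl]methyl}‑4‑methylphenol] (10 mol %), Ph3P=O (20 mol %), toluene, 4 °C; aq NH4Cl; then K2CO3 (0.2 equiv), MeOH, 0 °C
Reagents that add atoms: none
Why: Zinc–ProPhenol catalysed enantioselective alkynylation of an aldehyde, in which the methylzinc diynide made from 11 is delivered to the Re face of the enal inside the chiral dinuclear zinc pocket and so sets the (S) carbinol (to be confirmed by Mosher esters) with the (Z)‑alkene intact, after which methanolysis of the C–Si bond frees the terminal diyne.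

Step 6
Reactants: 13 (5S,6Z)‑tetradec‑6‑ene‑1,3‑diyn‑5‑ol; 14 N‑methoxy‑N‑methylacrylamide
Product: 15 (S)‑falcarinolone [(8S,9Z)‑8‑hydroxyheptadeca‑1,9‑diene‑4,6‑diyn‑3‑one]
Conditions: n‑BuLi (2.05 equiv), THF, −78 °C; 14 (1.2 equiv), −78 → −20 °C; poured into 1 M HCl/Et2O at 0 °C
Reagents that add atoms: none
Why: Weinreb ketone synthesis on an O,C‑dianion, in which the lithium diynide adds once to the amide, the chelated tetrahedral adduct survives until the inverse acidic quench, and the quench releases the vinyl ynone while keeping the liberated amine protonated so that it cannot add to the product; the lithium alkoxide masks the carbinol, whose configuration is untouched.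

Step 7
Reactants: 6 ferulenol; 15 (S)‑falcarinolone
Product: 16 target CNP0346147.1 [(3S)‑3‑((8S,9Z)‑8‑hydroxy‑3‑oxoheptadec‑9‑ene‑4,6‑diyn‑1‑yl)‑3‑((2E,6E)‑3,7,11‑trimethyldodeca‑2,6,10‑trien‑1‑yl)chromane‑2,4‑dione]
Conditions: 15 (1.3 equiv), quinine‑derived squaramide 3‑{[3,5‑bis(trifluoromethyl)phenyl]amino}‑4‑{[(8α,9S)‑6′‑methoxycinchonan‑9‑yl]amino}cyclobut‑3‑ene‑1,2‑dione (10 mol %), CH2Cl2, −30 °C, dark
Reagents that add atoms: none
Why: Proposed new method: a catalyst‑controlled Michael addition in which the acidic enol of 6 (pKa about 5) protonates the quinuclidine nitrogen to give a chiral ammonium enolate while the squaramide N–H groups bind the ynone carbonyl of 15, so that C3 attacks the unhindered vinyl terminus (not the substituted alkyne carbon) from one enolate face and sets the (S) quaternary centre (the remote carbinol exerts no control, the facial sense of this catalyst on this nucleophile is not established and must be assigned on the product, and the quinidine‑derived pseudoenantiomer would give the C3 epimer), the closest known reaction type being the cinchona‑alkaloid‑catalysed Michael addition of α‑substituted β‑keto esters to vinyl ketones that creates all‑carbon quaternary stereocentres, and C‑attack is the thermodynamic outcome because any O‑adduct reverts by retro‑oxa‑Michael reaction.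

**Compound list**
1 | ethyl acetate | CCOC(C)=O | starting material
2 | (2E,6E)‑farnesyl bromide | BrC/C=C(\C)CC/C=C(\C)CCC=C(C)C | starting material
3 | 2,2‑dimethyl‑4H‑1,3‑benzodioxin‑4‑one | CC1(C)OC(=O)c2ccccc2O1 | starting material
4 | ethyl (4E,8E)‑5,9,13‑trimethyltetradeca‑4,8,12‑trienoate (ethyl farnesylacetate) | CCOC(=O)CC/C=C(\C)CC/C=C(\C)CCC=C(C)C | intermediate
5 | ethyl (4E,8E)‑2‑(2‑hydroxybenzoyl)‑5,9,13‑trimethyltetradeca‑4,8,12‑trienoate (racemic) | CCOC(=O)C(C/C=C(\C)CC/C=C(\C)CCC=C(C)C)C(=O)c1ccccc1O | intermediate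
6 | ferulenol | O=c1oc2ccccc2c(O)c1C/C=C(\C)CC/C=C(\C)CCC=C(C)C | intermediate
7 | dec‑2‑yn‑1‑ol | CCCCCCCC#CCO | starting material
8 | (Z)‑dec‑2‑en‑1‑ol | CCCCCCC/C=C\CO | intermediate
9 | (Z)‑dec‑2‑enal | CCCCCCC/C=C\C=O | intermediate
10 | 1,4‑bis(trimethylsilyl)buta‑1,3‑diyne | C[Si](C)(C)C#CC#C[Si](C)(C)C | starting material
11 | buta‑1,3‑diyn‑1‑yl(trimethyl)silane | C[Si](C)(C)C#CC#C | intermediate
12 | (5S,6Z)‑1‑(trimethylsilyl)tetradec‑6‑ene‑1,3‑diyn‑5‑ol | CCCCCCC/C=C\[C@H](O)C#CC#C[Si](C)(C)C | intermediate
13 | (5S,6Z)‑tetradec‑6‑ene‑1,3‑diyn‑5‑ol | CCCCCCC/C=C\[C@H](O)C#CC#C | intermediate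
14 | N‑methoxy‑N‑methylacrylamide | C=CC(=O)N(C)OC | starting material
15 | (S)‑falcarinolone, (8S,9Z)‑8‑hydroxyheptadeca‑1,9‑diene‑4,6‑diyn‑3‑one | CCCCCCC/C=C\[C@H](O)C#CC#CC(=O)C=C | intermediate
16 | CNP0346147.1, (3S)‑3‑((8S,9Z)‑8‑hydroxy‑3‑oxoheptadec‑9‑ene‑4,6‑diyn‑1‑yl)‑3‑((2E,6E)‑farnesyl)chromane‑2,4‑dione | CCCCCCC/C=C\[C@H](O)C#CC#CC(=O)CC[C@@]1(C/C=C(\C)CC/C=C(\C)CCC=C(C)C)C(=O)Oc2ccccc2C1=O | target

**Step count**
Total: 7 steps. Longest linear sequence: 5 steps (compounds 7 → 8 → 9 → 13 → 15 → 16, that is steps 2, 3, 5, 6 and 7).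

**Steps most likely to fail, with fallbacks**

Step 1. Three operations share one flask: lithio ethyl acetate can self‑condense before it is alkylated, and lactonisation of the dianion of 5 may be slow. The fallback sets out from 2 and buys the ring instead of building it. The sodium salt of 4‑hydroxycoumarin F1 (NaH, THF, 2 equiv of F1 to suppress double alkylation) is C‑allylated with 2 under Pd(PPh3)4 (5 mol %, zerovalent palladium, THF, rt). The soft enolate attacks the unsubstituted terminus of the π‑allyl complex, and any O‑farnesyl ether re‑ionises and is funnelled to carbon. This comes back to the route at 6.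

Step 6. The vinyl ynone can polymerise, or can take up the liberated amine or the alkoxide in a conjugate addition. The fallback sets out from 13 and replaces acyl transfer by aldehyde addition and oxidation. Silylation (TBSCl, imidazole, DMF) gives the silyl ether F2. Its lithium diynide (n‑BuLi, THF, −78 °C) adds to acrolein to give the allylic alcohol F3 as both C3 epimers. MnO2 (CH2Cl2, rt) oxidises it to the silylated vinyl ynone F4, and HF·pyridine (THF, 0 °C) removes the silyl group. This comes back to the route at 15.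

Step 7 (the greatest risk). Facial selectivity on a 3‑substituted 4‑hydroxycoumarin is untested, the alkyne carbon is a second electrophilic site, and retro‑Michael reaction could erode the quaternary centre. The fallback sets out from 6 and 15 and gives up catalyst control. Et3N (10 mol %, CH2Cl2, 0 °C) gives 16 together with its C3 epimer F5 in roughly equal amounts. The two are diastereomers and are separated by preparative HPLC on an amylose tris(3,5‑dimethylphenylcarbamate) phase. This comes back to the route at 16.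

**Further compounds**
F1 | step 1 | 4‑hydroxycoumarin | O=c1cc(O)c2ccccc2o1
F2 | step 6 | tert‑butyl(dimethyl){[(5S,6Z)‑tetradec‑6‑ene‑1,3‑diyn‑5‑yl]oxy}silane | CCCCCCC/C=C\[C@H](O[Si](C)(C)C(C)(C)C)C#CC#C
F3 | step 6 | (8S,9Z)‑8‑[(tert‑butyldimethylsilyl)oxy]heptadeca‑1,9‑diene‑4,6‑diyn‑3‑ol (both C3 epimers) | CCCCCCC/C=C\[C@H](O[Si](C)(C)C(C)(C)C)C#CC#CC(O)C=C
F4 | step 6 | (8S,9Z)‑8‑[(tert‑butyldimethylsilyl)oxy]heptadeca‑1,9‑diene‑4,6‑diyn‑3‑one | CCCCCCC/C=C\[C@H](O[Si](C)(C)C(C)(C)C)C#CC#CC(=O)C=C
F5 | step 7 | (3R) epimer of 16 | CCCCCCC/C=C\[C@H](O)C#CC#CC(=O)CC[C@]1(C/C=C(\C)CC/C=C(\C)CCC=C(C)C)C(=O)Oc2ccccc2C1=O
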